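**Strategy.** The route rests on cutting the C2–C3 bond of the oxolane ring. Both carbons carry oxygen (ring O1 on C2, the hydroxyl on C3) and C2 also bears the first alkene carbon of the diene, so C2 is made nucleophilic as the oxygen-bearing γ-carbon of a (Z)-alkoxyallyl pinacol boronate tethered through O1, C5 and C4 to the C3 aldehyde. Releasing that aldehyde from its dimethyl acetal triggers an intramolecular allylboration that forms C2–C3, closes the ring, sets C2 and C3 under control of the C5 methyl stereocentre and leaves the C2 vinyl group. Cross-metathesis to an enal, olefination with a chlorinated isocoumarin-3-ylmethyl phosphonate and global desilylation finish the synthesis.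

Key step: step 5

Remark: atoms are labelled oxolane O1, C2 (dienyl carbon), C3 (hydroxyl), C4, C5 (methyl) and isocoumarin C1 (carbonyl) to C8a; commercial methyl orsellinate lacks the chlorine of the target, so it is chlorinated first, and this chlorination is assumed to go to the carbon between the 4-hydroxyl and the methyl group, the usual site for orsellinate esters.

Step 1
Reactants: 1 ethyl (3S)-3-hydroxybutanoate; 2 allyl 2,2,2-trichloroacetimidate
Product: 3 ethyl (3S)-3-(prop-2-en-1-yloxy)butanoate
Conditions: TfOH (cat.), CH2Cl2/cyclohexane, 0 °C to rt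
Reagents that add atoms: none
Why: Acid-catalysed trichloroacetimidate O-alkylation etherifies the hydroxyl without base, so the β-hydroxy ester cannot undergo retro-aldol cleavage or elimination, and the stereocentre is retained because its C–O bond is not broken.

Step 2
Reactants: 3 ethyl (3S)-3-(prop-2-en-1-yloxy)butanoate
Product: 5 (3S)-3-(prop-2-en-1-yloxy)butanal, via aluminium hemiacetal 4 (not isolated)
Conditions: i-Bu2AlH (1.05 equiv), CH2Cl2, −78 °C; MeOH, then aq. potassium sodium tartrate
Reagents that add atoms: none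
Why: Partial reduction of an ester with i-Bu2AlH at −78 °C stops at hemiacetal 4, held by chelation of aluminium to the β-ether oxygen, and the aldehyde appears only on aqueous work-up, so over-reduction is avoided.

Step 3
Reactants: 5 (3S)-3-(prop-2-en-1-yloxy)butanal
Product: 6 (3S)-1,1-dimethoxy-3-(prop-2-en-1-yloxy)butane
Conditions: HC(OMe)3, PPTS (cat.), MeOH, rt
Reagents that add atoms: trimethyl orthoformate, COC(OC)OC
Why: Acid-catalysed acetalisation, with the orthoformate as methoxy donor and water scavenger, masks the aldehyde in a form inert to alkyllithium reagents, and the weak pyridinium acid does not eliminate the β-allyloxy group.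

Step 4
Reactants: 6 (3S)-1,1-dimethoxy-3-(prop-2-en-1-yloxy)butane; 7 2-isopropoxy-4,4,5,5-tetramethyl-1,3,2-dioxaborolane
Product: 10 2-[(2Z)-3-{[(2S)-4,4-dimethoxybutan-2-yl]oxy}prop-2-en-1-yl]-4,4,5,5-tetramethyl-1,3,2-dioxaborolane, via (Z)-alkoxyallyllithium 8 (not isolated), via lithium isopropoxyborate 9 (not isolated)
Conditions: s-BuLi, TMEDA, THF, −78 °C; then 7, −78 °C; aq. NH4Cl, −78 °C to rt
Reagents that add atoms: none
Why: Allylic lithiation of an allyl ether gives the oxygen-chelated (Z)-alkoxyallyllithium 8, which the borate ester captures at the carbon remote from oxygen (γ-borylation of an α-alkoxyallyl anion) to give ate complex 9, and protonation releases isopropanol and the Z boronate.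

Step 5
Reactants: 10 2-[(2Z)-3-{[(2S)-4,4-dimethoxybutan-2-yl]oxy}prop-2-en-1-yl]-4,4,5,5-tetramethyl-1,3,2-dioxaborolane
Product: 13 (2S,3S,5S)-2-ethenyl-5-methyloxolan-3-ol, via boryl aldehyde 11 (not isolated), via pinacol borate ester 12 (not isolated)
Conditions: Yb(OTf)3 (10 mol %), MeCN/H2O (9:1), rt
Reagents that add atoms: water, O
Why: Yb(OTf)3 in wet acetonitrile activates the dimethyl acetal by coordination and hydrolyses it to aldehyde 11, while the enol ether, which would need C-protonation, should survive the almost neutral medium; in 11 the carbonyl oxygen complexes boron and the C2–C3 bond forms in a chair-like six-atom cyclic array with allyl transposition, giving borate 12, which the water present cleaves to 13. The closest known reaction type is the intramolecular allylboration of γ-(ω-oxoalkoxy)allylboronates unmasked from acetals, used to make 2-vinyl-3-hydroxy cyclic ethers with six- and seven-membered rings. The oxolane closes by C–C bond formation in a 5-exo-trig mode, nucleophilic C2 attacking the aldehyde carbon whose C=O bond lies outside the new ring. The cis relation between the C2 vinyl group and the C3 oxygen comes from the Z enol ether, because its oxygen substituent must stand axial in the chair. The absolute sense at C2 and C3 is relayed from C5: the chair is cis-fused to the forming five-membered ring and the C5 methyl group is expected on the outer face of this bicycle, anti to both new substituents, which corresponds to 2S,3S. The step therefore needs facial selectivity, resting on the one methyl group, and needs cyclisation to outrun β-elimination of the alkoxy group from 11, which the intramolecular boron delivery at room temperature should secure.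

Step 6
Reactants: 13 (2S,3S,5S)-2-ethenyl-5-methyloxolan-3-ol
Product: 14 {[(2S,3S,5S)-2-ethenyl-5-methyloxolan-3-yl]oxy}triethylsilane
Conditions: Et3SiCl, imidazole, CH2Cl2, 0 °C to rt
Reagents that add atoms: chlorotriethylsilane, CC[Si](Cl)(CC)CC
Why: Routine silyl ether formation at the secondary alcohol shields C3–OH from the base of the later olefination and turns the volatile alcohol into a compound that is easy to purify.

Step 7
Reactants: 14 {[(2S,3S,5S)-2-ethenyl-5-methyloxolan-3-yl]oxy}triethylsilane; 15 (2E)-but-2-enal (crotonaldehyde)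
Product: 16 (2E)-3-[(2S,3S,5S)-5-methyl-3-(triethylsilyloxy)oxolan-2-yl]prop-2-enal
Conditions: second-generation Hoveyda–Grubbs catalyst (5 mol %), 15 (excess), CH2Cl2, 40 °C
Reagents that add atoms: none
Why: Olefin cross-metathesis between the terminal vinyl group and an excess of the electron-poor enal is selective for the cross product and, being reversible, should deliver the E enal while the ether, silyl ether and stereocentres remain untouched.

Step 8
Reactants: 17 methyl 2,4-dihydroxy-6-methylbenzoate (methyl orsellinate)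
Product: 18 methyl 3-chloro-4,6-dihydroxy-2-methylbenzoate
Conditions: SO2Cl2 (1.0 equiv), Et2O, 0 °C to rt
Reagents that add atoms: sulfuryl chloride, O=S(=O)(Cl)Cl
Why: Electrophilic aromatic chlorination of the resorcinol ring goes mainly to the carbon para to the ester-chelated hydroxyl and ortho to the free one, which is the usual outcome for orsellinate esters, and the isomeric chloro and dichloro by-products can be removed by crystallisation.

Step 9
Reactants: 18 methyl 3-chloro-4,6-dihydroxy-2-methylbenzoate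
Product: 19 methyl 3-chloro-4,6-bis(methoxymethoxy)-2-methylbenzoate
Conditions: NaH, MOMCl, DMF, 0 °C to rt
Reagents that add atoms: chloromethyl methyl ether, COCCl
Why: Williamson-type alkylation of both phenoxides gives acetal ethers that tolerate lithium amide bases and are later removed by acid.

Step 10
Reactants: 19 methyl 3-chloro-4,6-bis(methoxymethoxy)-2-methylbenzoate; 20 2-chloro-N-methoxy-N-methylacetamide
Product: 23 methyl 3-chloro-2-(3-chloro-2-oxopropyl)-4,6-bis(methoxymethoxy)benzoate, via benzylic lithium reagent 21 (not isolated), via tetrahedral lithium adduct 22 (not isolated)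
Conditions: LiN(i-Pr)2 (1.1 equiv), THF, −78 °C; then 20, −78 °C; AcOH, −78 °C
Reagents that add atoms: none
Why: Lateral lithiation of the ortho-toluate gives the benzylic anion 21, a vinylogous ester enolate, whose acylation by the Weinreb amide stops at the chelated adduct 22 and gives the α-chloro ketone only on cold acidic quench, so no second addition or epoxide closure occurs.

Step 11
Reactants: 23 methyl 3-chloro-2-(3-chloro-2-oxopropyl)-4,6-bis(methoxymethoxy)benzoate
Product: 25 5-chloro-3-(chloromethyl)-6,8-dihydroxy-1H-isochromen-1-one, via diphenol keto ester 24 (not isolated)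
Conditions: conc. HCl, MeOH, 50 °C
Reagents that add atoms: none
Why: Acidic methanolysis cleaves both MOM acetals to give 24, and the same acid promotes enol lactonisation (attack of the ketone enol oxygen on the ester with loss of methanol) to the conjugated isocoumarin, the thermodynamically favoured product.

Step 12
Reactants: 25 5-chloro-3-(chloromethyl)-6,8-dihydroxy-1H-isochromen-1-one
Product: 26 6,8-bis[(tert-butyldimethylsilyl)oxy]-5-chloro-3-(chloromethyl)-1H-isochromen-1-one
Conditions: TBSOTf, 2,6-lutidine, CH2Cl2, 0 °C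
Reagents that add atoms: tert-butyldimethylsilyl trifluoromethanesulfonate, CC(C)(C)[Si](C)(C)OS(=O)(=O)C(F)(F)F
Why: Silylation with the silyl triflate and a hindered pyridine base protects both phenols, the carbonyl-chelated 8-OH included, without any nucleophile that could displace the allylic chloride.

Step 13
Reactants: 26 6,8-bis[(tert-butyldimethylsilyl)oxy]-5-chloro-3-(chloromethyl)-1H-isochromen-1-one
Product: 27 diethyl ({6,8-bis[(tert-butyldimethylsilyl)oxy]-5-chloro-1-oxo-1H-isochromen-3-yl}methyl)phosphonate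
Conditions: P(OEt)3 (neat), 130 °C
Reagents that add atoms: triethyl phosphite, CCOP(OCC)OCC
Why: Michaelis–Arbuzov reaction, in which the reactive allylic-type chloride alkylates phosphorus and dealkylation by chloride gives the phosphonate and chloroethane.

Step 14
Reactants: 27 diethyl ({6,8-bis[(tert-butyldimethylsilyl)oxy]-5-chloro-1-oxo-1H-isochromen-3-yl}methyl)phosphonate; 16 (2E)-3-[(2S,3S,5S)-5-methyl-3-(triethylsilyloxy)oxolan-2-yl]prop-2-enal
Product: 29 6,8-bis[(tert-butyldimethylsilyl)oxy]-5-chloro-3-{(1E,3E)-4-[(2S,3S,5S)-5-methyl-3-(triethylsilyloxy)oxolan-2-yl]buta-1,3-dien-1-yl}-1H-isochromen-1-one, via lithium phosphonate carbanion 28 (not isolated)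
Conditions: LiN(SiMe3)2 (1.0 equiv to 27), THF, −78 °C; then 16, −78 to 0 °C
Reagents that add atoms: none
Why: Horner–Wadsworth–Emmons olefination, in which the preformed, vinylogously stabilised carbanion 28 adds to the enal carbonyl and eliminates phosphate to give the new disubstituted alkene with E geometry, the low temperature and absence of excess base protecting the γ-alkoxy enal from deprotonation.

Step 15
Reactants: 29 6,8-bis[(tert-butyldimethylsilyl)oxy]-5-chloro-3-{(1E,3E)-4-[(2S,3S,5S)-5-methyl-3-(triethylsilyloxy)oxolan-2-yl]buta-1,3-dien-1-yl}-1H-isochromen-1-one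
Product: 30 5-chloro-6,8-dihydroxy-3-{(1E,3E)-4-[(2S,3S,5S)-3-hydroxy-5-methyloxolan-2-yl]buta-1,3-dien-1-yl}-1H-isochromen-1-one
Conditions: Bu4NF, AcOH (1:1), THF, 0 °C to rt
Reagents that add atoms: none
Why: Fluoride-induced desilylation removes the two aryl silyl ethers and the triethylsilyl ether in one operation, and buffering with acetic acid keeps the lactone, the diene and the allylic C2–O1 bond away from strongly basic or acidic conditions.

**Compound list**

1 | ethyl (3S)-3-hydroxybutanoate | C[C@H](O)CC(=O)OCC | starting material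
2 | prop-2-en-1-yl 2,2,2-trichloroethanimidate (allyl trichloroacetimidate) | C=CCOC(=N)C(Cl)(Cl)Cl | starting material
3 | ethyl (3S)-3-(prop-2-en-1-yloxy)butanoate | C[C@H](OCC=C)CC(=O)OCC | intermediate
4 | [(3S)-1-ethoxy-3-(prop-2-en-1-yloxy)butoxy]bis(2-methylpropyl)alumane (aluminium hemiacetal of 3) | C[C@H](OCC=C)CC(OCC)O[Al](CC(C)C)CC(C)C | intermediate
5 | (3S)-3-(prop-2-en-1-yloxy)butanal | C[C@H](OCC=C)CC=O | intermediate
6 | (3S)-1,1-dimethoxy-3-(prop-2-en-1-yloxy)butane | C[C@H](OCC=C)CC(OC)OC | intermediate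
7 | 2-isopropoxy-4,4,5,5-tetramethyl-1,3,2-dioxaborolane | CC(C)OB1OC(C)(C)C(C)(C)O1 | starting material
8 | (2Z)-3-{[(2S)-4,4-dimethoxybutan-2-yl]oxy}prop-2-en-1-yllithium | C[C@H](O/C=C\C[Li])CC(OC)OC | intermediate
9 | lithium {(2Z)-3-{[(2S)-4,4-dimethoxybutan-2-yl]oxy}prop-2-en-1-yl}(isopropoxy)(pinacolato)borate | [Li+].C[C@H](O/C=C\C[B-]1(OC(C)C)OC(C)(C)C(C)(C)O1)CC(OC)OC | intermediate
10 | 2-[(2Z)-3-{[(2S)-4,4-dimethoxybutan-2-yl]oxy}prop-2-en-1-yl]-4,4,5,5-tetramethyl-1,3,2-dioxaborolane | C[C@H](O/C=C\CB1OC(C)(C)C(C)(C)O1)CC(OC)OC | intermediate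
11 | (3S)-3-{[(1Z)-3-(4,4,5,5-tetramethyl-1,3,2-dioxaborolan-2-yl)prop-1-en-1-yl]oxy}butanal | C[C@H](O/C=C\CB1OC(C)(C)C(C)(C)O1)CC=O | intermediate
12 | 2-{[(2S,3S,5S)-2-ethenyl-5-methyloxolan-3-yl]oxy}-4,4,5,5-tetramethyl-1,3,2-dioxaborolane | C[C@H]1C[C@H](OB2OC(C)(C)C(C)(C)O2)[C@H](C=C)O1 | intermediate
13 | (2S,3S,5S)-2-ethenyl-5-methyloxolan-3-ol (vinyl and hydroxyl cis, methyl trans to both) | C[C@H]1C[C@H](O)[C@H](C=C)O1 | intermediate
14 | {[(2S,3S,5S)-2-ethenyl-5-methyloxolan-3-yl]oxy}triethylsilane | C[C@H]1C[C@H](O[Si](CC)(CC)CC)[C@H](C=C)O1 | intermediate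
15 | (2E)-but-2-enal (crotonaldehyde) | C/C=C/C=O | starting material
16 | (2E)-3-[(2S,3S,5S)-5-methyl-3-(triethylsilyloxy)oxolan-2-yl]prop-2-enal | C[C@H]1C[C@H](O[Si](CC)(CC)CC)[C@H](/C=C/C=O)O1 | intermediate
17 | methyl 2,4-dihydroxy-6-methylbenzoate | COC(=O)c1c(C)cc(O)cc1O | starting material
18 | methyl 3-chloro-4,6-dihydroxy-2-methylbenzoate | COC(=O)c1c(C)c(Cl)c(O)cc1O | intermediate
19 | methyl 3-chloro-4,6-bis(methoxymethoxy)-2-methylbenzoate | COC(=O)c1c(C)c(Cl)c(OCOC)cc1OCOC | intermediate
20 | 2-chloro-N-methoxy-N-methylacetamide | CON(C)C(=O)CCl | starting material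
21 | {[2-chloro-6-(methoxycarbonyl)-3,5-bis(methoxymethoxy)phenyl]methyl}lithium | [Li]Cc1c(Cl)c(OCOC)cc(OCOC)c1C(=O)OC | intermediate
22 | lithium 1-chloro-3-[2-chloro-6-(methoxycarbonyl)-3,5-bis(methoxymethoxy)phenyl]-2-[methoxy(methyl)amino]propan-2-olate | [Li]OC(CCl)(Cc1c(Cl)c(OCOC)cc(OCOC)c1C(=O)OC)N(C)OC | intermediate
23 | methyl 3-chloro-2-(3-chloro-2-oxopropyl)-4,6-bis(methoxymethoxy)benzoate | COC(=O)c1c(CC(=O)CCl)c(Cl)c(OCOC)cc1OCOC | intermediate
24 | methyl 3-chloro-2-(3-chloro-2-oxopropyl)-4,6-dihydroxybenzoate | COC(=O)c1c(CC(=O)CCl)c(Cl)c(O)cc1O | intermediate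
25 | 5-chloro-3-(chloromethyl)-6,8-dihydroxy-1H-isochromen-1-one | O=c1oc(CCl)cc2c(Cl)c(O)cc(O)c12 | intermediate
26 | 6,8-bis[(tert-butyldimethylsilyl)oxy]-5-chloro-3-(chloromethyl)-1H-isochromen-1-one | O=c1oc(CCl)cc2c(Cl)c(O[Si](C)(C)C(C)(C)C)cc(O[Si](C)(C)C(C)(C)C)c12 | intermediate
27 | diethyl ({6,8-bis[(tert-butyldimethylsilyl)oxy]-5-chloro-1-oxo-1H-isochromen-3-yl}methyl)phosphonate | CCOP(=O)(OCC)Cc1cc2c(Cl)c(O[Si](C)(C)C(C)(C)C)cc(O[Si](C)(C)C(C)(C)C)c2c(=O)o1 | intermediate
28 | lithium salt of 27 deprotonated at the CH2 between phosphorus and isocoumarin C3 | [Li]C(c1cc2c(Cl)c(O[Si](C)(C)C(C)(C)C)cc(O[Si](C)(C)C(C)(C)C)c2c(=O)o1)P(=O)(OCC)OCC | intermediate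
29 | 6,8-bis[(tert-butyldimethylsilyl)oxy]-5-chloro-3-{(1E,3E)-4-[(2S,3S,5S)-5-methyl-3-(triethylsilyloxy)oxolan-2-yl]buta-1,3-dien-1-yl}-1H-isochromen-1-one | C[C@H]1C[C@H](O[Si](CC)(CC)CC)[C@H](/C=C/C=C/c2cc3c(Cl)c(O[Si](C)(C)C(C)(C)C)cc(O[Si](C)(C)C(C)(C)C)c3c(=O)o2)O1 | intermediate
30 | 5-chloro-6,8-dihydroxy-3-{(1E,3E)-4-[(2S,3S,5S)-3-hydroxy-5-methyloxolan-2-yl]buta-1,3-dien-1-yl}-1H-isochromen-1-one | C[C@H]1C[C@H](O)[C@H](/C=C/C=C/c2cc3c(Cl)c(O)cc(O)c3c(=O)o2)O1 | target

**Step count.** 15 steps in total. The longest linear sequence is 9 steps (steps 1–7, 14, 15); the arene branch (steps 8–13) joins at step 14.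

**Steps most likely to fail**

1. Step 5. The single C5 methyl group may not discriminate the two faces well enough, so that ring closure on the wrong face gives the all-cis isomer beside 13. The enol ether may also hydrolyse before the acetal opens. The fallback sets out from ester 3 and rejoins the route at enal 16; it builds the ring by carbenoid chemistry with an established 2,5-trans preference. Saponification of 3 (LiOH, THF/H2O) gives (3S)-3-(prop-2-en-1-yloxy)butanoic acid F1. Isobutyl chloroformate and Et3N convert it into the mixed carbonic anhydride F2, which diazomethane turns into (4S)-1-diazo-4-(prop-2-en-1-yloxy)pentan-2-one F3. Cu(acac)2 (cat.) in refluxing THF generates the carbenoid; ylide formation at the ether oxygen and [2,3]-sigmatropic shift of the allyl group should give (2S,5S)-5-methyl-2-(prop-2-en-1-yl)oxolan-3-one F4, with allyl trans to methyl. LiBH(s-Bu)3 at −78 °C should attack anti to the C2 substituent and give the 2,3-cis alcohol (2S,3S,5S)-5-methyl-2-(prop-2-en-1-yl)oxolan-3-ol F5. Silylation (Et3SiCl, imidazole) gives triethyl{[(2S,3S,5S)-5-methyl-2-(prop-2-en-1-yl)oxolan-3-yl]oxy}silane F6. Alkene migration with H2-activated [Ir(cod)(PMePh2)2]PF6 gives the propenyl compound triethyl{[(2S,3S,5S)-5-methyl-2-[(1E)-prop-1-en-1-yl]oxolan-3-yl]oxy}silane F7. Cross-metathesis of F7 with 15 under the conditions of step 7 then gives 16.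

2. Step 10. Proton transfer from the acidic α-chloro amide to anion 21, or attack of 21 at the C–Cl carbon, may outpace acyl transfer and return 19. The fallback sets out from 19 (through 21) and rejoins at 25; it introduces the side-chain carbon as an alcohol and chlorinates later. Anion 21 is acylated with commercial 2-[(tert-butyldimethylsilyl)oxy]-N-methoxy-N-methylacetamide to give the adduct lithium 1-[(tert-butyldimethylsilyl)oxy]-3-[2-chloro-6-(methoxycarbonyl)-3,5-bis(methoxymethoxy)phenyl]-2-[methoxy(methyl)amino]propan-2-olate F8. Cold acidic quench gives methyl 2-{3-[(tert-butyldimethylsilyl)oxy]-2-oxopropyl}-3-chloro-4,6-bis(methoxymethoxy)benzoate F9. HCl in MeOH at 50 °C strips the silyl and MOM groups and closes the lactone to 5-chloro-6,8-dihydroxy-3-(hydroxymethyl)-1H-isochromen-1-one F10. Appel-type chlorination (PPh3, N-chlorosuccinimide, THF) converts only the primary allylic alcohol and gives 25.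

3. Step 14. Carbanion 28 may deprotonate enal 16 at C2 (vinylogous enolisation), which would scramble C2 or expel the silyloxy group; the new alkene may also form with incomplete E selectivity. The fallback sets out from chloride 26 and rejoins at 29; it uses a far less basic phosphorus ylide. Heating 26 with PPh3 in toluene gives ({6,8-bis[(tert-butyldimethylsilyl)oxy]-5-chloro-1-oxo-1H-isochromen-3-yl}methyl)triphenylphosphonium chloride F11. K2CO3 and 18-crown-6 in CH2Cl2 generate the ylide 6,8-bis[(tert-butyldimethylsilyl)oxy]-5-chloro-3-[(triphenyl-λ5-phosphanylidene)methyl]-1H-isochromen-1-one F12, which undergoes Wittig olefination with 16. The by-product 6,8-bis[(tert-butyldimethylsilyl)oxy]-5-chloro-3-{(1Z,3E)-4-[(2S,3S,5S)-5-methyl-3-(triethylsilyloxy)oxolan-2-yl]buta-1,3-dien-1-yl}-1H-isochromen-1-one F13 formed beside 29 is converted into 29 by iodine-catalysed isomerisation (cat. I2, daylight).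

**Further compounds**

F1 | step 5 | (3S)-3-(prop-2-en-1-yloxy)butanoic acid | C[C@H](OCC=C)CC(=O)O
F2 | step 5 | (3S)-3-(prop-2-en-1-yloxy)butanoic 2-methylpropyl carbonic anhydride | C[C@H](OCC=C)CC(=O)OC(=O)OCC(C)C
F3 | step 5 | (4S)-1-diazo-4-(prop-2-en-1-yloxy)pentan-2-one | C[C@H](OCC=C)CC(=O)C=[N+]=[N-]
F4 | step 5 | (2S,5S)-5-methyl-2-(prop-2-en-1-yl)oxolan-3-one | C[C@H]1CC(=O)[C@H](CC=C)O1
F5 | step 5 | (2S,3S,5S)-5-methyl-2-(prop-2-en-1-yl)oxolan-3-ol | C[C@H]1C[C@H](O)[C@H](CC=C)O1
F6 | step 5 | triethyl{[(2S,3S,5S)-5-methyl-2-(prop-2-en-1-yl)oxolan-3-yl]oxy}silane | C[C@H]1C[C@H](O[Si](CC)(CC)CC)[C@H](CC=C)O1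
F7 | step 5 | triethyl{[(2S,3S,5S)-5-methyl-2-[(1E)-prop-1-en-1-yl]oxolan-3-yl]oxy}silane | C[C@H]1C[C@H](O[Si](CC)(CC)CC)[C@H](/C=C/C)O1
F8 | step 10 | lithium 1-[(tert-butyldimethylsilyl)oxy]-3-[2-chloro-6-(methoxycarbonyl)-3,5-bis(methoxymethoxy)phenyl]-2-[methoxy(methyl)amino]propan-2-olate | [Li]OC(CO[Si](C)(C)C(C)(C)C)(Cc1c(Cl)c(OCOC)cc(OCOC)c1C(=O)OC)N(C)OC
F9 | step 10 | methyl 2-{3-[(tert-butyldimethylsilyl)oxy]-2-oxopropyl}-3-chloro-4,6-bis(methoxymethoxy)benzoate | COC(=O)c1c(CC(=O)CO[Si](C)(C)C(C)(C)C)c(Cl)c(OCOC)cc1OCOC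
F10 | step 10 | 5-chloro-6,8-dihydroxy-3-(hydroxymethyl)-1H-isochromen-1-one | O=c1oc(CO)cc2c(Cl)c(O)cc(O)c12
F11 | step 14 | ({6,8-bis[(tert-butyldimethylsilyl)oxy]-5-chloro-1-oxo-1H-isochromen-3-yl}methyl)triphenylphosphonium chloride | [Cl-].O=c1oc(C[P+](c2ccccc2)(c2ccccc2)c2ccccc2)cc2c(Cl)c(O[Si](C)(C)C(C)(C)C)cc(O[Si](C)(C)C(C)(C)C)c12
F12 | step 14 | 6,8-bis[(tert-butyldimethylsilyl)oxy]-5-chloro-3-[(triphenyl-λ5-phosphanylidene)methyl]-1H-isochromen-1-one | O=c1oc(C=P(c2ccccc2)(c2ccccc2)c2ccccc2)cc2c(Cl)c(O[Si](C)(C)C(C)(C)C)cc(O[Si](C)(C)C(C)(C)C)c12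
F13 | step 14 | 6,8-bis[(tert-butyldimethylsilyl)oxy]-5-chloro-3-{(1Z,3E)-4-[(2S,3S,5S)-5-methyl-3-(triethylsilyloxy)oxolan-2-yl]buta-1,3-dien-1-yl}-1H-isochromen-1-one | C[C@H]1C[C@H](O[Si](CC)(CC)CC)[C@H](/C=C/C=C\c2cc3c(Cl)c(O[Si](C)(C)C(C)(C)C)cc(O[Si](C)(C)C(C)(C)C)c3c(=O)o2)O1
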